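all flasks: substrate 0.20 mM
- teal: one stirred flow tank at steady state, fed with the mixture as stated, mean residence time 150 s
- red: one stirred flow tank at steady state, fed with the mixture as stated, mean residence time 50 s
- blue: everything together in a closed stirred flask, run for 50 s; time 50 s

    target ⇌ isomer of the product (K1 = 2.3, k1 = 0.0068 s⁻¹)
    2 substrate → homo dimer (k2 = 91 M⁻¹ s⁻¹)
    substrate → target (k3 = 2.4 × 10⁻⁴ s⁻¹)
    target → over-reaction product (k4 = 9.5 × 10⁻⁶ s⁻¹)
    substrate + 2 target → 3 target (k5 = 6.8 × 10⁵ M⁻² s⁻¹)

1. order of the set-ups by the share of target in all that became target or isomer of the product, at the outlet or at the end, highest first (teal / red / blue)
2. share of target in all that became target or isomer of the product, at the outlet or at the end, teal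
3. share of target in all that became target or isomer of the product, at the outlet or at the end, red
4. share of target in all that became target or isomer of the product, at the outlet or at the end, blue

- in percentages every species weighs as the substrate in it: one homo dimer counts as two
- a step written with two of one species runs at k times the square of its concentration and takes two of it each time
- the stated concentrations are those of everything mixed, before any reaction; amounts are the same in each set-up
- the share counts what is present at the end, not what went on to other products
- run time (blue): 50 s

**Two clocks.** Time in the vessel is one clock. The other is the time target and isomer of the product need to swing towards equilibrium. I call this the swing time (the relaxation time): the reciprocal of the forward and back constants of step 1 added together, 102 s. At equilibrium target holds 30.3 % of the pair.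

**Tank share.** Target is formed first and the isomer comes from it, so I reckon just the isomer. In a steady tank both leave by the same outflow, and step 4 is slow beside step 1. The supply of target therefore cancels, and the isomer holds its equilibrium share times stay/(stay + swing time), where the stay is the mean residence time. Teal stays longer than the swing time, so I get 58.6 % target. Red stays 50 s, less than the swing time, so I get 77.1 %.

**Closed flask.** In blue nothing leaves, so target ages with the run. Target as old as the run itself keeps 73.1 %. Target of the mean age under even formation, 25.0 s, keeps 84.9 %. The first half-life of substrate by dimerisation is 27.5 s, shorter than the run, so formation comes early and I expect a little less than that, still above red.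

**The forecast.** The forecast gives blue > red > teal, with teal 58.6 %, red 77.2 % and blue 83.1 %, holding that the tank ratio “depends only on the isomerisation constants and the residence time”.

**The result.** The flask gives blue > red > teal: teal 58.6 %, red 77.1 %, blue 83.2 %. With the loss of target to isomer of the product struck out both ways, blue reads 100 %. Blue's 83.2 % stands above the 73.1 % of its oldest target. Read at 3.0 min, blue has run 1.76 swing times, so its oldest target keeps 42.3 %, and that neighbour reads 55.3 %.

(Its constants are those of an exercise, and the outcome is calculated.)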